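**Plan**

Locants used throughout: C1 ester carbon, C2 CH(CH3), C3 and C6 the dioxane carbons (O2 on C3, O1 on C6), C7–C12 the side chain (C9=C10 olefin), C13 the cyclohexene carbon that carries the chain.
Retrosynthesis cuts, in this order: C12–C13 (made last), C11=C12 and C9=C10 (two Wittig olefinations), C6–C7 (allyl group onto a peroxycarbenium ion), O2–C3 (ring closure), C2–C3 (aldol).
Forward order: aldol chain C1–C6, then the 1,2-dioxane ring closed at O2–C3, then quaternary C6 by allylation, then growth of the chain to the C9–C12 diene, then oxidation of C1 to the ester, and finally attachment of the cyclohexene ring, which is bought as its ketone.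
Enabling feature: C12 is homoallylic to C9=C10, so it is the end carbon of a conjugated diene whose only monosubstituted double bond is C11=C12 (boron goes to C12); C13 lies between the quaternary C(CH3)2 carbon and the C(CH3)= carbon of the six-membered carbocycle, so 2,2,6-trimethylcyclohexanone enolises one way only and gives a single enol triflate.
Stereochemistry: C2 and C3 come from an auxiliary-controlled Evans syn aldol, and C3 is then inverted in the SN2 ring closure; C6 comes from axial attack on the six-membered peroxycarbenium ion, cis to the equatorial C3 side chain; the E olefin comes from a stabilised ylide.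

Key step: step 17

Remark: compounds 9 and 10 are carried as both epimers at the ketal carbon C6; this is of no consequence because step 8 passes through the planar peroxycarbenium ion.

**Route**

Step 1
Reactants: 1 ethyl 4-methylpent-4-enoate
Product: 2 4-methylpent-4-enal
Conditions: i-Bu2AlH, CH2Cl2, −78 °C; aq. KNaC4H4O6 work-up; used as a solution
Reagents that add atoms: none
Why: Partial reduction of an ester to the aldehyde: at −78 °C the tetrahedral aluminium alkoxide persists until work-up, so over-reduction is avoided.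

Step 2
Reactants: 3 (4S)-4-benzyl-3-propanoyl-1,3-oxazolidin-2-one; 2 4-methylpent-4-enal
Product: 5 (4S)-4-benzyl-3-[(2S,3R)-3-hydroxy-2,6-dimethylhept-6-enoyl]-1,3-oxazolidin-2-one, via dibutylboron Z-enolate 4 (not isolated)
Conditions: Bu2BOTf, i-Pr2NEt, CH2Cl2, 0 °C; then 2, −78 → 0 °C; pH 7 buffer, MeOH, 30% H2O2
Reagents that add atoms: none
Why: Evans syn aldol reaction: the Z boron enolate reacts through a closed chair transition state in which the benzyl group of the auxiliary shields one enolate face, which should set C2 (S) and C3 (R) together as the syn pair.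

Step 3
Reactants: 5 (4S)-4-benzyl-3-[(2S,3R)-3-hydroxy-2,6-dimethylhept-6-enoyl]-1,3-oxazolidin-2-one
Product: 6 (2R,3R)-2,6-dimethylhept-6-ene-1,3-diol
Conditions: LiBH4, MeOH (1 equiv), THF, 0 °C
Reagents that add atoms: none
Why: Reductive removal of the auxiliary: LiBH4 attacks the exocyclic imide carbonyl selectively and gives the 1,3-diol with both stereocentres unchanged (C2 becomes R only through the change of substituent priorities).

Step 4
Reactants: 6 (2R,3R)-2,6-dimethylhept-6-ene-1,3-diol
Product: 7 (2R,3R)-1-{[tert-butyl(diphenyl)silyl]oxy}-2,6-dimethylhept-6-en-3-ol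
Conditions: t-BuPh2SiCl, imidazole, CH2Cl2, 0 °C
Reagents that add atoms: tert-butyl(chloro)diphenylsilane, CC(C)(C)[Si](Cl)(c1ccccc1)c1ccccc1
Why: Silylation with a bulky silyl chloride is selective for the primary C1 hydroxyl over the hindered secondary C3 hydroxyl.

Step 5
Reactants: 7 (2R,3R)-1-{[tert-butyl(diphenyl)silyl]oxy}-2,6-dimethylhept-6-en-3-ol
Product: 8 (2R,3R)-1-{[tert-butyl(diphenyl)silyl]oxy}-2,6-dimethylhept-6-en-3-yl methanesulfonate
Conditions: MsCl, Et3N, CH2Cl2, 0 °C
Reagents that add atoms: methanesulfonyl chloride, CS(=O)(=O)Cl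
Why: Sulfonylation at oxygen (retention at C3) turns the C3 hydroxyl into the leaving group for the later ring closure.

Step 6
Reactants: 8 (2R,3R)-1-{[tert-butyl(diphenyl)silyl]oxy}-2,6-dimethylhept-6-en-3-yl methanesulfonate
Product: 9 (2R,3R)-1-{[tert-butyl(diphenyl)silyl]oxy}-6-hydroperoxy-6-methoxy-2-methylheptan-3-yl methanesulfonate (both C6 epimers)
Conditions: O3, CH2Cl2/MeOH, −78 °C; N2 purge; concentration without a reductant
Reagents that add atoms: ozone, [O-][O+]=O; methanol, CO
Why: Ozonolysis in methanol: the 1,1-disubstituted alkene is cleaved to formaldehyde and the more substituted carbonyl oxide, which methanol traps as the α-methoxy hydroperoxide, so that both oxygens of the future O–O bond are placed on C6.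

Step 7
Reactants: 9 (2R,3R)-1-{[tert-butyl(diphenyl)silyl]oxy}-6-hydroperoxy-6-methoxy-2-methylheptan-3-yl methanesulfonate
Product: 10 tert-butyl{(2R)-2-[(3S)-6-methoxy-6-methyl-1,2-dioxan-3-yl]propoxy}diphenylsilane (both C6 epimers)
Conditions: KOtBu, 18-crown-6, THF, 0 °C
Reagents that add atoms: none
Why: Intramolecular Williamson-type alkylation of a hydroperoxide (6-exo-tet SN2 ring closure): the peroxy anion displaces the C3 mesylate with inversion, which closes the 1,2-dioxane and should turn (3R) into the required (3S), while C1 at the alcohol oxidation level offers no E1cB pathway.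

Step 8
Reactants: 10 tert-butyl{(2R)-2-[(3S)-6-methoxy-6-methyl-1,2-dioxan-3-yl]propoxy}diphenylsilane
Product: 11 tert-butyl{(2R)-2-[(3S,6R)-6-methyl-6-(prop-2-en-1-yl)-1,2-dioxan-3-yl]propoxy}diphenylsilane
Conditions: allyltrimethylsilane, TiCl4, CH2Cl2, −78 °C
Reagents that add atoms: allyltrimethylsilane, C=CC[Si](C)(C)C
Why: Hosomi–Sakurai allylation of a cyclic peroxyketal: TiCl4 ionises the C6–OMe bond to a six-membered peroxycarbenium ion whose half-chair carries the C3 side chain pseudo-equatorial, and axial attack of the allylsilane on the face that leads to a chair should place the allyl group cis to that side chain, which sets the quaternary C6 centre in the sense the target requires.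

Step 9
Reactants: 11 tert-butyl{(2R)-2-[(3S,6R)-6-methyl-6-(prop-2-en-1-yl)-1,2-dioxan-3-yl]propoxy}diphenylsilane
Product: 13 3-[(3S,6S)-6-[(2R)-1-{[tert-butyl(diphenyl)silyl]oxy}propan-2-yl]-3-methyl-1,2-dioxan-3-yl]propan-1-ol, via B-alkyl-9-BBN adduct 12 (not isolated)
Conditions: 9-BBN, THF, 0 °C → rt; then 30% H2O2, aq. NaOAc, 0 °C → rt
Reagents that add atoms: hydrogen peroxide, OO
Why: Anti-Markovnikov hydroboration–oxidation: 9-BBN puts boron on the terminal carbon C9 and the acetate-buffered peroxide oxidation replaces it by OH, with the dialkyl O–O bond and the silyl ether left alone.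

Step 10
Reactants: 13 3-[(3S,6S)-6-[(2R)-1-{[tert-butyl(diphenyl)silyl]oxy}propan-2-yl]-3-methyl-1,2-dioxan-3-yl]propan-1-ol
Product: 14 3-[(3R,6S)-6-[(2R)-1-{[tert-butyl(diphenyl)silyl]oxy}propan-2-yl]-3-methyl-1,2-dioxan-3-yl]propanal
Conditions: DMP (1,1,1-triacetoxy-1,1-dihydro-1,2-benziodoxol-3(1H)-one), CH2Cl2, rt
Reagents that add atoms: none
Why: Periodinane oxidation of a primary alcohol to the aldehyde under neutral, non-aqueous conditions that leave the O–O bond and the silyl ether intact (C6 becomes R only through the change of priorities).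

Step 11
Reactants: 14 3-[(3R,6S)-6-[(2R)-1-{[tert-butyl(diphenyl)silyl]oxy}propan-2-yl]-3-methyl-1,2-dioxan-3-yl]propanal
Product: 15 (2E)-5-[(3S,6S)-6-[(2R)-1-{[tert-butyl(diphenyl)silyl]oxy}propan-2-yl]-3-methyl-1,2-dioxan-3-yl]-2-methylpent-2-enal
Conditions: Ph3P=C(CH3)CHO, toluene, 80 °C
Reagents that add atoms: 2-(triphenyl-λ5-phosphanylidene)propanal, CC(C=O)=P(c1ccccc1)(c1ccccc1)c1ccccc1
Why: Wittig olefination with a carbonyl-stabilised ylide, which reacts with the saturated aldehyde in preference to the enal product and should give the E trisubstituted C9=C10 double bond (chain trans to CHO).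

Step 12
Reactants: 15 (2E)-5-[(3S,6S)-6-[(2R)-1-{[tert-butyl(diphenyl)silyl]oxy}propan-2-yl]-3-methyl-1,2-dioxan-3-yl]-2-methylpent-2-enal
Product: 16 tert-butyl{(2R)-2-[(3S,6S)-6-methyl-6-[(3E)-4-methylhexa-3,5-dien-1-yl]-1,2-dioxan-3-yl]propoxy}diphenylsilane
Conditions: Ph3PCH3Br, KN(SiMe3)2, THF, 0 °C; then 15, −78 → 0 °C
Reagents that add atoms: methyltriphenylphosphonium bromide, C[P+](c1ccccc1)(c1ccccc1)c1ccccc1.[Br-]
Why: Wittig methylenation of the enal carbonyl (1,2-addition) completes the conjugated diene and supplies C12 as the terminal alkene carbon without touching the E C9=C10 bond.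

Step 13
Reactants: 16 tert-butyl{(2R)-2-[(3S,6S)-6-methyl-6-[(3E)-4-methylhexa-3,5-dien-1-yl]-1,2-dioxan-3-yl]propoxy}diphenylsilane
Product: 17 (2R)-2-[(3S,6S)-6-methyl-6-[(3E)-4-methylhexa-3,5-dien-1-yl]-1,2-dioxan-3-yl]propan-1-ol
Conditions: Bu4NF, AcOH, THF, 0 °C → rt
Reagents that add atoms: none
Why: Fluoride-driven cleavage of the silyl ether, buffered with acetic acid so that no base-induced (Kornblum–DeLaMare-type) fragmentation of the dioxane can occur.

Step 14
Reactants: 17 (2R)-2-[(3S,6S)-6-methyl-6-[(3E)-4-methylhexa-3,5-dien-1-yl]-1,2-dioxan-3-yl]propan-1-ol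
Product: 19 (2S)-2-[(3S,6S)-6-methyl-6-[(3E)-4-methylhexa-3,5-dien-1-yl]-1,2-dioxan-3-yl]propanoic acid, via aldehyde 18 (not isolated)
Conditions: TEMPO (cat.), PhI(OAc)2, MeCN/H2O, rt
Reagents that add atoms: water, O
Why: Oxoammonium (TEMPO) oxidation of the primary alcohol through the aldehyde hydrate to the acid at near-neutral pH, under which the α-stereocentre C2, the diene and the O–O bond should be stable.

Step 15
Reactants: 19 (2S)-2-[(3S,6S)-6-methyl-6-[(3E)-4-methylhexa-3,5-dien-1-yl]-1,2-dioxan-3-yl]propanoic acid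
Product: 20 methyl (2S)-2-[(3S,6S)-6-methyl-6-[(3E)-4-methylhexa-3,5-dien-1-yl]-1,2-dioxan-3-yl]propanoate
Conditions: Me3SiCHN2, toluene/MeOH, 0 °C
Reagents that add atoms: (trimethylsilyl)diazomethane, C[Si](C)(C)C=[N+]=[N-]
Why: Methyl ester formation by O-alkylation of the carboxylic acid with the diazoalkane, a base-free esterification that cannot epimerise C2 or open the β-peroxy ester.

Step 16
Reactants: 21 2,2,6-trimethylcyclohexan-1-one
Product: 23 2,6,6-trimethylcyclohex-1-en-1-yl trifluoromethanesulfonate, via lithium enolate 22 (not isolated)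
Conditions: LiN(i-Pr)2, THF, −78 → 0 °C; then PhNTf2, 0 °C → rt
Reagents that add atoms: N-phenylbis(trifluoromethanesulfonimide), O=S(=O)(N(c1ccccc1)S(=O)(=O)C(F)(F)F)C(F)(F)F
Why: Enolate O-triflation: only one α-carbon of the ketone bears a hydrogen because the other is quaternary, so deprotonation and trapping can give only the enol triflate with the leaving group on the future C13.

Step 17
Reactants: 20 methyl (2S)-2-[(3S,6S)-6-methyl-6-[(3E)-4-methylhexa-3,5-dien-1-yl]-1,2-dioxan-3-yl]propanoate; 23 2,6,6-trimethylcyclohex-1-en-1-yl trifluoromethanesulfonate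
Product: 25 methyl (2S)-2-[(3S,6S)-6-methyl-6-[(3E)-4-methyl-6-(2,6,6-trimethylcyclohex-1-en-1-yl)hex-3-en-1-yl]-1,2-dioxan-3-yl]propanoate, via B-alkyl-9-BBN adduct 24 (not isolated)
Conditions: 9-BBN, THF, 0 °C → rt; then 23, Pd(dppf)Cl2 (cat.), AsPh3 (cat.), Cs2CO3, DMF/H2O, rt
Reagents that add atoms: none
Why: 9-BBN adds across the monosubstituted C11=C12 double bond of the diene with boron on C12, and the resulting primary alkylborane, activated as its hydroxyborate, transfers C12 to the alkenylpalladium formed by oxidative addition of zerovalent palladium into the C13–O bond of the triflate; reductive elimination then forms C12–C13. The closest known reaction type is the B-alkyl Suzuki–Miyaura coupling of 9-BBN-derived primary alkylboranes with hindered enol triflates. No ring is closed and no stereocentre is created, so no closure mode or control element applies; the three dioxane stereocentres and the E olefin are carried through unchanged. The step needs site selectivity between the two double bonds of the diene and regioselective B–H addition, and the substrate secures both: C11=C12 is the only monosubstituted alkene, C9=C10 is trisubstituted, and the bulky borane places boron on the terminal carbon. It also needs a single triflate regioisomer, which the quaternary C(CH3)2 carbon next to C13 guarantees, and β-hydride elimination from the alkylpalladium is held back by the wide-bite-angle dppf ligand. The dialkyl O–O bond, the ester and the C2 centre should survive the mild borane, the carbonate base and room temperature; once the bond is formed the target is complete, with no helper group left to remove.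

**Compound list**

1 | ethyl 4-methylpent-4-enoate | CCOC(=O)CCC(C)=C | starting material
2 | 4-methylpent-4-enal | O=CCCC(C)=C | intermediate
3 | (4S)-4-benzyl-3-propanoyl-1,3-oxazolidin-2-one | CCC(=O)N1[C@@H](Cc2ccccc2)COC1=O | starting material
4 | dibutylboron Z-enolate of 3 | C/C=C(\OB(CCCC)CCCC)N1[C@@H](Cc2ccccc2)COC1=O | intermediate
5 | (4S)-4-benzyl-3-[(2S,3R)-3-hydroxy-2,6-dimethylhept-6-enoyl]-1,3-oxazolidin-2-one | O=C(N1[C@@H](Cc2ccccc2)COC1=O)[C@@H](C)[C@H](O)CCC(C)=C | intermediate
6 | (2R,3R)-2,6-dimethylhept-6-ene-1,3-diol | OC[C@@H](C)[C@H](O)CCC(C)=C | intermediate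
7 | (2R,3R)-1-{[tert-butyl(diphenyl)silyl]oxy}-2,6-dimethylhept-6-en-3-ol | CC(C)(C)[Si](c1ccccc1)(c1ccccc1)OC[C@@H](C)[C@H](O)CCC(C)=C | intermediate
8 | (2R,3R)-1-{[tert-butyl(diphenyl)silyl]oxy}-2,6-dimethylhept-6-en-3-yl methanesulfonate | CC(C)(C)[Si](c1ccccc1)(c1ccccc1)OC[C@@H](C)[C@H](OS(C)(=O)=O)CCC(C)=C | intermediate
9 | (2R,3R)-1-{[tert-butyl(diphenyl)silyl]oxy}-6-hydroperoxy-6-methoxy-2-methylheptan-3-yl methanesulfonate (both C6 epimers) | CC(C)(C)[Si](c1ccccc1)(c1ccccc1)OC[C@@H](C)[C@H](OS(C)(=O)=O)CCC(C)(OC)OO | intermediate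
10 | tert-butyl{(2R)-2-[(3S)-6-methoxy-6-methyl-1,2-dioxan-3-yl]propoxy}diphenylsilane (both C6 epimers) | CC(C)(C)[Si](c1ccccc1)(c1ccccc1)OC[C@@H](C)[C@@H]1CCC(C)(OC)OO1 | intermediate
11 | tert-butyl{(2R)-2-[(3S,6R)-6-methyl-6-(prop-2-en-1-yl)-1,2-dioxan-3-yl]propoxy}diphenylsilane | CC(C)(C)[Si](c1ccccc1)(c1ccccc1)OC[C@@H](C)[C@@H]1CC[C@](C)(CC=C)OO1 | intermediate
12 | 9-{3-[(3S,6S)-6-[(2R)-1-{[tert-butyl(diphenyl)silyl]oxy}propan-2-yl]-3-methyl-1,2-dioxan-3-yl]propyl}-9-borabicyclo[3.3.1]nonane | CC(C)(C)[Si](c1ccccc1)(c1ccccc1)OC[C@@H](C)[C@@H]1CC[C@](C)(CCCB2C3CCCC2CCC3)OO1 | intermediate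
13 | 3-[(3S,6S)-6-[(2R)-1-{[tert-butyl(diphenyl)silyl]oxy}propan-2-yl]-3-methyl-1,2-dioxan-3-yl]propan-1-ol | CC(C)(C)[Si](c1ccccc1)(c1ccccc1)OC[C@@H](C)[C@@H]1CC[C@](C)(CCCO)OO1 | intermediate
14 | 3-[(3R,6S)-6-[(2R)-1-{[tert-butyl(diphenyl)silyl]oxy}propan-2-yl]-3-methyl-1,2-dioxan-3-yl]propanal | CC(C)(C)[Si](c1ccccc1)(c1ccccc1)OC[C@@H](C)[C@@H]1CC[C@](C)(CCC=O)OO1 | intermediate
15 | (2E)-5-[(3S,6S)-6-[(2R)-1-{[tert-butyl(diphenyl)silyl]oxy}propan-2-yl]-3-methyl-1,2-dioxan-3-yl]-2-methylpent-2-enal | CC(C)(C)[Si](c1ccccc1)(c1ccccc1)OC[C@@H](C)[C@@H]1CC[C@](C)(CC/C=C(\C)C=O)OO1 | intermediate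
16 | tert-butyl{(2R)-2-[(3S,6S)-6-methyl-6-[(3E)-4-methylhexa-3,5-dien-1-yl]-1,2-dioxan-3-yl]propoxy}diphenylsilane | CC(C)(C)[Si](c1ccccc1)(c1ccccc1)OC[C@@H](C)[C@@H]1CC[C@](C)(CC/C=C(\C)C=C)OO1 | intermediate
17 | (2R)-2-[(3S,6S)-6-methyl-6-[(3E)-4-methylhexa-3,5-dien-1-yl]-1,2-dioxan-3-yl]propan-1-ol | OC[C@@H](C)[C@@H]1CC[C@](C)(CC/C=C(\C)C=C)OO1 | intermediate
18 | (2S)-2-[(3S,6S)-6-methyl-6-[(3E)-4-methylhexa-3,5-dien-1-yl]-1,2-dioxan-3-yl]propanal | O=C[C@@H](C)[C@@H]1CC[C@](C)(CC/C=C(\C)C=C)OO1 | intermediate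
19 | (2S)-2-[(3S,6S)-6-methyl-6-[(3E)-4-methylhexa-3,5-dien-1-yl]-1,2-dioxan-3-yl]propanoic acid | OC(=O)[C@@H](C)[C@@H]1CC[C@](C)(CC/C=C(\C)C=C)OO1 | intermediate
20 | methyl (2S)-2-[(3S,6S)-6-methyl-6-[(3E)-4-methylhexa-3,5-dien-1-yl]-1,2-dioxan-3-yl]propanoate | COC(=O)[C@@H](C)[C@@H]1CC[C@](C)(CC/C=C(\C)C=C)OO1 | intermediate
21 | 2,2,6-trimethylcyclohexan-1-one | CC1CCCC(C)(C)C1=O | starting material
22 | lithium 2,6,6-trimethylcyclohex-1-en-1-olate | [Li+].[O-]C1=C(C)CCCC1(C)C | intermediate
23 | 2,6,6-trimethylcyclohex-1-en-1-yl trifluoromethanesulfonate | CC1=C(OS(=O)(=O)C(F)(F)F)C(C)(C)CCC1 | intermediate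
24 | methyl (2S)-2-[(3S,6S)-6-[(3E)-6-(9-borabicyclo[3.3.1]nonan-9-yl)-4-methylhex-3-en-1-yl]-6-methyl-1,2-dioxan-3-yl]propanoate | COC(=O)[C@@H](C)[C@@H]1CC[C@](C)(CC/C=C(\C)CCB2C3CCCC2CCC3)OO1 | intermediate
25 | methyl (2S)-2-[(3S,6S)-6-methyl-6-[(3E)-4-methyl-6-(2,6,6-trimethylcyclohex-1-en-1-yl)hex-3-en-1-yl]-1,2-dioxan-3-yl]propanoate | COC(=O)[C@@H](C)[C@@H]1CC[C@](C)(CC/C=C(\C)CCC2=C(C)CCCC2(C)C)OO1 | target

**Step count**

Total steps: 17. Longest linear sequence: 16 (steps 1–15 and 17); step 16 is a one-step side branch.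

**Steps most likely to fail, with fallbacks**

Step 17. Transfer of the alkyl group from boron to the hindered, tetrasubstituted alkenylpalladium may be slow. Protodeboronation, reduction of the O–O bond by the borate or by zerovalent palladium, and base-induced opening of the β-peroxy ester could then compete. The fallback changes the carbon nucleophile to an organozinc, so that no borate, hydroxide or carbonate is present during the metal-catalysed union. It sets out from 20: hydroboration with 9-BBN and acetate-buffered H2O2 oxidation (as in step 9) should give the hydroxy ester F1. Appel iodination (I2, PPh3, imidazole, CH2Cl2, 0 °C) should convert it into the iodo ester F2. Zinc insertion (Zn dust, LiCl, THF) should give the alkylzinc iodide F3. Negishi coupling of F3 with 23 (Pd2(dba)3, SPhos, THF, rt) returns to the route at 25.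

Step 8. Ionisation by TiCl4 may trigger heterolytic O–O cleavage and fragmentation of the ring faster than the weakly nucleophilic allylsilane traps the cation, and capture through both half-chairs would erode facial selectivity at C6. The fallback makes the C6–C7 bond by a Mukaiyama-type addition instead, with a much stronger and bulkier π-nucleophile and only catalytic silyl triflate. It sets out from 10: 1-(tert-butyldimethylsilyloxy)-1-methoxyethene with Me3SiOTf (cat.) in CH2Cl2 at −78 °C should give the dioxanyl acetate F4, by the same axial attack. Reduction with i-Bu2AlH at −78 °C should give the dioxanyl acetaldehyde F5. Wittig methylenation (Ph3P=CH2, THF, −78 °C) returns to the route at 11.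

Step 7. E2 elimination of the α-branched secondary mesylate by the peroxy anion or by the alkoxide base may outrun the 6-exo substitution. The fallback replaces the base-promoted sulfonate displacement by an acid-promoted opening of an oxetane, in which no strong base is present. It sets out from 6: selective tosylation of the primary hydroxyl (TsCl, pyridine, 0 °C) should give the monotosylate F6, and KOtBu in THF should close it to the oxetane F7 with C3 unchanged. Ozonolysis in CH2Cl2/MeOH (as in step 6) should give the oxetanyl hydroperoxy ketal F8. Me3SiOTf (cat.) in CH2Cl2 at low temperature should then induce 6-exo attack of the hydroperoxide on the oxetane carbon C3 with inversion, giving the dioxanyl propanol F9. Silylation (t-BuPh2SiCl, imidazole) returns to the route at 10.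

Further compounds
F1 | step 17 | methyl (2S)-2-[(3S,6S)-6-[(3E)-6-hydroxy-4-methylhex-3-en-1-yl]-6-methyl-1,2-dioxan-3-yl]propanoate | COC(=O)[C@@H](C)[C@@H]1CC[C@](C)(CC/C=C(\C)CCO)OO1
F2 | step 17 | methyl (2S)-2-[(3S,6S)-6-[(3E)-6-iodo-4-methylhex-3-en-1-yl]-6-methyl-1,2-dioxan-3-yl]propanoate | COC(=O)[C@@H](C)[C@@H]1CC[C@](C)(CC/C=C(\C)CCI)OO1
F3 | step 17 | iodo{(3E)-6-[(3S,6S)-6-[(2S)-1-methoxy-1-oxopropan-2-yl]-3-methyl-1,2-dioxan-3-yl]-3-methylhex-3-en-1-yl}zinc | COC(=O)[C@@H](C)[C@@H]1CC[C@](C)(CC/C=C(\C)CC[Zn]I)OO1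
F4 | step 8 | methyl 2-[(3R,6S)-6-[(2R)-1-{[tert-butyl(diphenyl)silyl]oxy}propan-2-yl]-3-methyl-1,2-dioxan-3-yl]acetate | CC(C)(C)[Si](c1ccccc1)(c1ccccc1)OC[C@@H](C)[C@@H]1CC[C@](C)(CC(=O)OC)OO1
F5 | step 8 | 2-[(3R,6S)-6-[(2R)-1-{[tert-butyl(diphenyl)silyl]oxy}propan-2-yl]-3-methyl-1,2-dioxan-3-yl]acetaldehyde | CC(C)(C)[Si](c1ccccc1)(c1ccccc1)OC[C@@H](C)[C@@H]1CC[C@](C)(CC=O)OO1
F6 | step 7 | (2R,3R)-3-hydroxy-2,6-dimethylhept-6-en-1-yl 4-methylbenzenesulfonate | Cc1ccc(cc1)S(=O)(=O)OC[C@@H](C)[C@H](O)CCC(C)=C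
F7 | step 7 | (2R,3R)-3-methyl-2-(3-methylbut-3-en-1-yl)oxetane | C1[C@@H](C)[C@H](O1)CCC(C)=C
F8 | step 7 | (2R,3R)-2-(3-hydroperoxy-3-methoxybutyl)-3-methyloxetane (both epimers at the ketal carbon) | C1[C@@H](C)[C@H](O1)CCC(C)(OC)OO
F9 | step 7 | (2R)-2-[(3S)-6-methoxy-6-methyl-1,2-dioxan-3-yl]propan-1-ol (both C6 epimers) | OC[C@@H](C)[C@@H]1CCC(C)(OC)OO1
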